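The earlier runs and the new flask were generated by integration on assumed constants; scatter was added.

At 10 min, the time of reading, each of the five flasks holds some over-reaction product, and you want to know how much.

| flask | first end groups | third end groups | solid second end groups | temperature | remark | time |
|---|---|---|---|---|---|---|
| violet | 0.26 M | 0.13 M | 0.286 M | 20 °C | run made earlier |  |
| grey | 0.26 M | 0.13 M | 0.14 M | 31 °C | run made earlier |  |
| teal | 0.26 M | 0.13 M | 0.57 M | 20 °C | run made earlier |  |
| blue | 0.26 M | 0.20 M | 0.286 M | 31 °C | run made earlier |  |
| elm | 0.26 M (fed, over 6.0 min) | 0.130 M | 0.286 M | 25 °C | all else is in the flask from the start; the feed brings no volume worth counting | 10 min |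
| oak | 0.26 M | 0.130 M | 0.286 M |  | everything together at the start at −5 °C, warmed to 25 °C at 6.0 min | 10 min |
| maple | 0.26 M | 0.130 M (in portions, 3, over 6.0 min) | 0.286 M | 25 °C | first portion at the start, last at 6.0 min | 10 min |
| alder | 0.26 M (fed, over 6.0 min) | 0.130 M | 0.286 M |  | the addition at −5 °C, then warmed to 25 °C; the feed brings no volume worth counting | 10 min |
| cedar | 0.26 M | 0.130 M | 0.286 M | 25 °C | everything together at the start | 10 min |

- violet (time / min: over-reaction product / %, links / %): 1.00: 0.6, 14.2; 2.00: 2.9, 32.6; 3.00: 0.5, 43.8; 4.00: 2.6, 47.2; 5.00: 4.2, 49.0; 6.00: 4.5, 48.8
- grey (time / min: over-reaction product / %, links / %): 0.417: 1.9, 5.5; 1.33: 0.3, 21.9; 2.00: 1.4, 23.3; 3.00: 2.9, 20.9; 5.00: 5.9, 21.6; 6.00: 10.2, 17.3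
- teal (time / min: over-reaction product / %, links / %): 0.417: 1.7, 3.7; 1.33: 0, 20.4; 2.00: 1.2, 31.1; 3.00: 1.2, 47.1; 5.00: 3.5, 71.3; 6.00: 5.5, 77.5
- blue (time / min: over-reaction product / %, links / %): 0.500: 0.8, 8.6; 0.833: 0.7, 13.2; 1.50: 2.6, 28.8; 3.00: 6.4, 40.3; 6.00: 15.3, 31.9

(scatter of a reading: 1 percentage point)

- the flask that comes out highest in amount of over-reaction product, in percent of the first end groups charged, or "all alike" when all lie within 1.5 percentage points (elm / oak / maple / alder / cedar / all alike)
- over-reaction product at the end, in percent of the first end groups charged, elm
- over-reaction product at the end, in percent of the first end groups charged, oak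
- over-reaction product at the end, in percent of the first end groups charged, maple
- over-reaction product at the end, in percent of the first end groups charged, alder
- over-reaction product at the end, in percent of the first end groups charged, cedar

- at the start none of the solid second end groups is in solution

Set the product against the links that stood before it, using the area under the link curve, with links as a fraction of the charge. In the violet run, 4.5 % of product over an area of 2.11 min reads 0.0213 min⁻¹. At 31 °C, the grey run reads 0.0904 min⁻¹ and the blue run 0.0850 min⁻¹, although c(third end groups) was 0.13 M in grey and 0.20 M in blue. Solid second end groups differed too, 0.14 M in grey and 0.286 M in blue, so I leave both out of this rate. Interpolating on a log scale from violet to the mean of those two gives 0.0405 min⁻¹ at 25 °C. This is the link constant, the fraction of links passing into over-reaction product per minute, a first-order constant.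

Two versions of the flask kept warm from the start, with its first end groups in at once, can be solved in the head. In the low one, the whole charge of third end groups stands from the start, and links with their product level off as in violet at 53.3 %, arriving on average 1.50 min late, which gives 15.5 %. I take that for cedar. In the high one, third end groups take nothing and the first end groups are links from the start, which the charge allows, and that gives 33.3 %. Maple starts with a third of its third end groups, so my reckoning puts it between the two and above cedar.

The forecast names cedar, with 11.3 % for elm, 6.5 % for oak, 9.5 % for maple, 6.3 % for alder and 11.8 % for cedar. It ties the rate of over-reaction to third end groups as well as to links, where mine leaves them out: “Maple: less third group early, about 10%”.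

The flasks give 9.22 % for elm, 7.34 % for oak, 18.8 % for maple, 6.73 % for alder and 15.7 % for cedar, so maple stands highest.

    second end groups ⇌ dormant form (K = 3.50, k = 0.00350 s⁻¹, Ea = 91.0 kJ mol⁻¹, ΔH = −50.0 kJ mol⁻¹)
    links → over-reaction product (k = 6.60 × 10⁻⁴ s⁻¹, Ea = 92.0 kJ mol⁻¹)
    first end groups + second end groups → links (k = 0.0660 M⁻¹ s⁻¹, Ea = 54.0 kJ mol⁻¹)
    solid second end groups ⇌ second end groups, rate k4*(cs4 - [second end groups]) while solid is left; crystals form when [second end groups] > cs4 (solubility = 0.200 M, k = 0.0170 s⁻¹)
    second end groups + third end groups → links of the second sort (k = 0.130 M⁻¹ s⁻¹, Ea = 47.0 kJ mol⁻¹)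
    (constants at 25 °C)

In maple, second end groups had a half-life of 0.81 min at 0.936 min by their step with first end groups and 2.2 min at 10.0 min, when their step with third end groups gave 1.3 min. Divided by the link constant 0.0405 min⁻¹, maple's product asks for a mean link level of 46.4 % over 10 min, beside 50.5 % at its end. A flask like maple but with 1.1 M of solid second end groups gave 24.5 % of over-reaction product, which asks for 60.5 %, beside 74.8 % of links at its end.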